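**Plan**
- Retrosynthesis: the two methyl ethers on the catechol ring (ring B) are removed last, and the outer phenol rings C and D are traced back to cyclohex-2-enones. The two bridge CH2–C(ring C) and CH2–C(ring D) bonds are then cut together, giving a two-armed organomagnesium core and two molecules of 3-ethoxycyclohex-2-enone. The diaryl ether C–O bond between rings A and B is cut last, to two benzaldehydes.
- Enabling feature: in each outer ring the hydroxyl-bearing carbon and the bridge-bearing carbon are 1,3 to each other. This is the relationship of C1 (C=O) and C3 (alkyl) in a 3-alkylcyclohex-2-enone, so each phenol can be carried as an enone.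
- Forward: an SNAr reaction joins rings A and B, and both formyl groups are grown into 2-bromoethyl arms (Wittig, hydroboration–oxidation, Appel). Magnesium insertion and a two-fold Stork–Danheiser addition attach the two preformed six-membered carbocycles, aerobic dehydrogenation turns them into rings C and D, and BBr3 frees the catechol.
- Stereochemistry: the target has no stereocentre and no stereogenic double bond, so nothing has to be set. The only stereocentres on the way, the carbinol carbons of the addition intermediate, are erased within the same step.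

Key step: step 6

Remark on the chemistry: the hydroxy-dimethoxybenzaldehyde is assumed to be purchasable, and the two-armed Grignard reagent is handled as a titrated THF solution that is the product of one step and the reactant of the next.

**Step 1**
Reactants: 1 3-hydroxy-4,5-dimethoxybenzaldehyde; 2 4-fluorobenzaldehyde
Product: 3 3-(4-formylphenoxy)-4,5-dimethoxybenzaldehyde
Conditions: K2CO3, DMF, 120 °C
Reagents that add atoms: none
Why: Nucleophilic aromatic substitution, in which the phenoxide of 1 displaces fluoride from the para-formyl-activated ring of 2 through a Meisenheimer adduct; neither aldehyde is enolisable.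

**Step 2**
Reactants: 3 3-(4-formylphenoxy)-4,5-dimethoxybenzaldehyde
Product: 4 5-ethenyl-1-(4-ethenylphenoxy)-2,3-dimethoxybenzene
Conditions: Ph3PCH3Br, KOt-Bu, THF, 0 °C to rt
Reagents that add atoms: methyltriphenylphosphonium bromide, C[P+](c1ccccc1)(c1ccccc1)c1ccccc1.[Br-]
Why: Double Wittig methylenation with the non-stabilised ylide should convert both non-enolisable aryl aldehydes into styrenes while the aryl ethers stay inert.

**Step 3**
Reactants: 4 5-ethenyl-1-(4-ethenylphenoxy)-2,3-dimethoxybenzene
Product: 6 2-{4-[5-(2-hydroxyethyl)-2,3-dimethoxyphenoxy]phenyl}ethan-1-ol, via bis(B-alkyl-9-BBN) adduct 5 (not isolated)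
Conditions: 9-BBN, THF, 0 °C to rt; then NaOH, H2O2, H2O, 0 °C to rt
Reagents that add atoms: hydrogen peroxide, OO
Why: Hydroboration–oxidation, in which 9-BBN places boron on the terminal carbon of each styrene for steric reasons and alkaline peroxide replaces boron by hydroxyl, giving the two primary 2-arylethanols.

**Step 4**
Reactants: 6 2-{4-[5-(2-hydroxyethyl)-2,3-dimethoxyphenoxy]phenyl}ethan-1-ol
Product: 7 5-(2-bromoethyl)-1-[4-(2-bromoethyl)phenoxy]-2,3-dimethoxybenzene
Conditions: CBr4, PPh3, CH2Cl2, 0 °C to rt
Reagents that add atoms: carbon tetrabromide, BrC(Br)(Br)Br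
Why: Appel reaction, in which bromide displaces the alkoxyphosphonium groups at the two unhindered primary carbons under neutral conditions that leave the ethers untouched.

**Step 5**
Reactants: 7 5-(2-bromoethyl)-1-[4-(2-bromoethyl)phenoxy]-2,3-dimethoxybenzene
Product: 8 bis-Grignard reagent bromo{2-[4-(5-{2-[bromomagnesio]ethyl}-2,3-dimethoxyphenoxy)phenyl]ethyl}magnesium (THF solution, titrated and used directly)
Conditions: Mg turnings (I2-activated, excess), THF, slow addition of 7 at high dilution, rt to 45 °C
Reagents that add atoms: magnesium, [Mg]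
Why: Grignard formation by oxidative insertion of magnesium metal into primary 2-arylethyl bromides is routine, and slow addition at high dilution should keep Wurtz-type coupling low.

**Step 6**
Reactants: 8 bis-Grignard reagent of the diaryl ether core; 9 3-ethoxycyclohex-2-en-1-one (3 equiv)
Product: 11 3-[2-(4-{2,3-dimethoxy-5-[2-(3-oxocyclohex-1-en-1-yl)ethyl]phenoxy}phenyl)ethyl]cyclohex-2-en-1-one, via bis(bromomagnesium alkoxide) 10 (not isolated)
Conditions: 8 added to 9, THF, 0 °C to rt; then 1 M HCl, THF/H2O, rt
Reagents that add atoms: water, O (source of the two enone carbonyl oxygens)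
Why: Each primary C–Mg bond of 8 adds to the carbonyl carbon of the vinylogous ester 9 to give the bis(tertiary allylic alkoxide) 10; on acidification the allylic C–O bond ionises with help from the ethoxy oxygen, water adds at the ethoxy-bearing carbon and ethanol is expelled, so the carbonyl reappears two carbons away and each arm ends on C3 of a cyclohex-2-enone. The closest known reaction type is the Stork–Danheiser alkylative 1,3-carbonyl transposition of 3-alkoxycyclohexenones with Grignard reagents, run here at both ends of one molecule. No ring is closed: the two six-membered carbocycles arrive intact in 9 and only the two CH2–C(ring) bonds of the bridges are made. No stereocentre remains in 11, because the two carbinol centres of 10 form without control and are erased in the hydrolysis. The step needs 1,2-addition in preference to conjugate addition or enolisation; the donor ethoxy group lowers the electrophilicity of the β-carbon, the unhindered primary alkylmagnesium prefers the carbonyl, and the excess of 9 should ensure that both termini react. The two arms are chemically equivalent primary homobenzylic organomagnesiums, so one operation serves both.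

**Step 7**
Reactants: 11 3-[2-(4-{2,3-dimethoxy-5-[2-(3-oxocyclohex-1-en-1-yl)ethyl]phenoxy}phenyl)ethyl]cyclohex-2-en-1-one
Product: 12 3-[2-(4-{5-[2-(3-hydroxyphenyl)ethyl]-2,3-dimethoxyphenoxy}phenyl)ethyl]phenol
Conditions: Pd(OCOCF3)2 (10 mol %), 2-(dimethylamino)pyridine (20 mol %), TsOH·H2O (40 mol %), O2 (1 atm), DMSO, 80 °C
Reagents that add atoms: none
Why: Palladium-catalysed aerobic dehydrogenation of cyclohexenones to phenols, in which a divalent palladium enolate at C6 of each enone undergoes β-hydride elimination to a cross-conjugated dienone that tautomerises to the 3-alkylphenol, while O2 returns zerovalent palladium to the divalent state.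

**Step 8**
Reactants: 12 3-[2-(4-{5-[2-(3-hydroxyphenyl)ethyl]-2,3-dimethoxyphenoxy}phenyl)ethyl]phenol
Product: 13 perrottetin F, 3-{4-[2-(3-hydroxyphenyl)ethyl]phenoxy}-5-[2-(3-hydroxyphenyl)ethyl]benzene-1,2-diol
Conditions: BBr3 (8 equiv), CH2Cl2, −78 °C to rt; then H2O, 0 °C
Reagents that add atoms: none
Why: Lewis-acid ether cleavage, in which BBr3 coordinates each methoxy oxygen and bromide removes the methyl group by SN2, while the diaryl ether, which has no sp3 carbon on oxygen, survives and aqueous work-up hydrolyses the aryl borates to the free catechol.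

**Compound list**

| No. | Name | SMILES | Role |
|---|---|---|---|
| 1 | 3-hydroxy-4,5-dimethoxybenzaldehyde | COc1cc(C=O)cc(O)c1OC | starting material |
| 2 | 4-fluorobenzaldehyde | O=Cc1ccc(F)cc1 | starting material |
| 3 | 3-(4-formylphenoxy)-4,5-dimethoxybenzaldehyde | O=Cc1ccc(Oc2cc(C=O)cc(OC)c2OC)cc1 | intermediate |
| 4 | 5-ethenyl-1-(4-ethenylphenoxy)-2,3-dimethoxybenzene | C=Cc1ccc(Oc2cc(C=C)cc(OC)c2OC)cc1 | intermediate |
| 5 | 9-[2-(4-{5-[2-(9-borabicyclo[3.3.1]nonan-9-yl)ethyl]-2,3-dimethoxyphenoxy}phenyl)ethyl]-9-borabicyclo[3.3.1]nonane (not isolated) | COc1cc(CCB2C3CCCC2CCC3)cc(Oc2ccc(CCB3C4CCCC3CCC4)cc2)c1OC | intermediate |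
| 6 | 2-{4-[5-(2-hydroxyethyl)-2,3-dimethoxyphenoxy]phenyl}ethan-1-ol | OCCc1ccc(Oc2cc(CCO)cc(OC)c2OC)cc1 | intermediate |
| 7 | 5-(2-bromoethyl)-1-[4-(2-bromoethyl)phenoxy]-2,3-dimethoxybenzene | BrCCc1ccc(Oc2cc(CCBr)cc(OC)c2OC)cc1 | intermediate |
| 8 | bis-Grignard reagent of 7, both CH2Br groups converted to CH2MgBr (THF solution) | Br[Mg]CCc1ccc(Oc2cc(CC[Mg]Br)cc(OC)c2OC)cc1 | intermediate |
| 9 | 3-ethoxycyclohex-2-en-1-one | CCOC1=CC(=O)CCC1 | starting material |
| 10 | bis(bromomagnesium) alkoxide of 3-ethoxy-1-[2-(4-{5-[2-(3-ethoxy-1-hydroxycyclohex-2-en-1-yl)ethyl]-2,3-dimethoxyphenoxy}phenyl)ethyl]cyclohex-2-en-1-ol (both carbinol centres uncontrolled, mixture; not isolated) | CCOC1=CC(CCc2ccc(Oc3cc(CCC4(O[Mg]Br)C=C(OCC)CCC4)cc(OC)c3OC)cc2)(O[Mg]Br)CCC1 | intermediate |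
| 11 | 3-[2-(4-{2,3-dimethoxy-5-[2-(3-oxocyclohex-1-en-1-yl)ethyl]phenoxy}phenyl)ethyl]cyclohex-2-en-1-one | O=C1C=C(CCc2ccc(Oc3cc(CCC4=CC(=O)CCC4)cc(OC)c3OC)cc2)CCC1 | intermediate |
| 12 | 3-[2-(4-{5-[2-(3-hydroxyphenyl)ethyl]-2,3-dimethoxyphenoxy}phenyl)ethyl]phenol | Oc1cccc(CCc2ccc(Oc3cc(CCc4cccc(O)c4)cc(OC)c3OC)cc2)c1 | intermediate |
| 13 | perrottetin F, 3-{4-[2-(3-hydroxyphenyl)ethyl]phenoxy}-5-[2-(3-hydroxyphenyl)ethyl]benzene-1,2-diol | Oc1cccc(CCc2ccc(Oc3cc(CCc4cccc(O)c4)cc(O)c3O)cc2)c1 | target |

Total step count: 8. Longest linear sequence: 8 steps (from 1 or 2 to 13); 9 enters at step 6.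

**Steps most likely to fail**

1. Magnesium insertion (step 5). Carbon–magnesium ends already formed may couple with unreacted carbon–bromine ends (Wurtz-type oligomerisation), or insertion may stop after one arm. The fallback sets out from 7. Finkelstein exchange (NaI, acetone, reflux) should give 5-(2-iodoethyl)-1-[4-(2-iodoethyl)phenoxy]-2,3-dimethoxybenzene F1. Lithium–iodine exchange with t-BuLi (4.2 equiv, Et2O/pentane, −78 °C) should then give the two-armed alkyllithium 5-(2-lithioethyl)-1-[4-(2-lithioethyl)phenoxy]-2,3-dimethoxybenzene F2 homogeneously and at low temperature, where coupling is slow. Transmetallation with MgBr2·OEt2 at −78 °C comes back to the route at 8.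

2. Two-fold addition and transposition (step 6). Proton transfer from the α-methylene groups of 9 to the Grignard reagent may compete with carbonyl addition, or only one terminus may add, leaving an arm reduced to ethyl. The fallback sets out from 4 and makes the same two bonds by B-alkyl Suzuki–Miyaura coupling. Hydroboration with 9-BBN as in step 3 gives 5, which is not oxidised but coupled in the same flask with commercial 3-bromocyclohex-2-en-1-one (O=C1C=C(Br)CCC1). The conditions would be PdCl2(dppf) (dppf = 1,1′-bis(diphenylphosphino)ferrocene), K3PO4, THF/DMF/H2O, 60 °C; oxidative addition of the bromoenone to zerovalent palladium, transmetallation from boron and reductive elimination come back to the route at 11. This fallback makes no compound outside the compound list (entry F0).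

3. Double aerobic dehydrogenation (step 7). The reaction may stall after one ring has aromatised, through aggregation of the catalyst to palladium black or binding of the phenolic product, or the electron-rich rings may degrade under O2 at 80 °C. The fallback sets out from 11 and uses α′-selenenylation and selenoxide elimination. Kinetic deprotonation at C6 of both enones with LiN(i-Pr)2 (2.3 equiv, THF, −78 °C) should give the bis(lithium dienolate) of 11 F3. Trapping with PhSeBr should give 6-(phenylselanyl)-3-[2-(4-{2,3-dimethoxy-5-[2-(3-oxo-4-(phenylselanyl)cyclohex-1-en-1-yl)ethyl]phenoxy}phenyl)ethyl]cyclohex-2-en-1-one F4 as a mixture of stereoisomers at the two selenium-bearing carbons. Oxidation with H2O2 and pyridine in CH2Cl2 (0 °C to rt) should pass through the corresponding bis(selenoxide) F5. Syn-elimination of F5 gives the cross-conjugated dienones, which tautomerise to the phenols, coming back to the route at 12.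

**Further compounds**
F1 | step 5 | 5-(2-iodoethyl)-1-[4-(2-iodoethyl)phenoxy]-2,3-dimethoxybenzene | ICCc1ccc(Oc2cc(CCI)cc(OC)c2OC)cc1
F2 | step 5 | 5-(2-lithioethyl)-1-[4-(2-lithioethyl)phenoxy]-2,3-dimethoxybenzene | [Li]CCc1ccc(Oc2cc(CC[Li])cc(OC)c2OC)cc1
F0 | step 6 | none | none
F3 | step 7 | bis(lithium dienolate) of 11, lithium 3-[2-(4-{2,3-dimethoxy-5-[2-(3-lithiooxycyclohexa-1,3-dien-1-yl)ethyl]phenoxy}phenyl)ethyl]cyclohexa-1,5-dien-1-olate | [Li]OC1=CCCC(CCc2ccc(Oc3cc(CCC4=CC(O[Li])=CCC4)cc(OC)c3OC)cc2)=C1
F4 | step 7 | bis(6-phenylselanyl) derivative of 11 (stereoisomer mixture at the two selenium-bearing carbons) | O=C1C=C(CCc2ccc(Oc3cc(CCC4=CC(=O)C([Se]c5ccccc5)CC4)cc(OC)c3OC)cc2)CCC1[Se]c1ccccc1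
F5 | step 7 | bis(selenoxide) of F4 (stereoisomer mixture) | O=C1C=C(CCc2ccc(Oc3cc(CCC4=CC(=O)C([Se](=O)c5ccccc5)CC4)cc(OC)c3OC)cc2)CCC1[Se](=O)c1ccccc1
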